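Numbering the core as 2,6-dioxabicyclo[3.3.0]octan-3-one (lactone ring A: C1, O2, C3, C4, C5; tetrahydrofuran ring B: C5, O6, C7, C8, C1), everything rests on closing ring B at C7–C8. The step exploits the 1,5 relationship, through O6, between C8 and a tertiary C7–H: C8 is generated as an alkylidene carbene on the C1 ketone of an open-chain (3S)-3-alkoxy-4-oxopentanoate and inserts into the C7–H of its (S)-configured secondary ether with retention. One operation closes ring B, makes the fully substituted C7 stereocentre from an epoxide-derived carbinol, and leaves a C8=C1 alkene onto which the C3 ester closes ring A. C5 is set by an oxazolidinone glycolate alkylation; the cis ring fusion then fixes C1.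

Key step: step 8

Remark: the target is read as (1S,5S,7S), with the C7 methyl group cis and the 12-phenyldodecyl chain trans to ring A; all starting materials are taken as commercial.

Step 1
Reactants: 1 11-bromoundec-1-ene; 2 iodobenzene
Product: 4 (11-bromoundecyl)benzene, via B-(11-bromoundecyl)-9-borabicyclo[3.3.1]nonane 3 (not isolated)
Conditions: 9-BBN, THF, 0 °C → rt; then 2, PdCl2(dppf) (3 mol%), AsPh3, Cs2CO3, DMF/THF/H2O, rt
Reagents that add atoms: none
Why: Anti-Markovnikov hydroboration of the terminal alkene followed by B-alkyl Suzuki–Miyaura coupling should join the fragments without touching the primary bromide, because zerovalent palladium inserts into the aryl iodide far faster than into an unactivated alkyl bromide.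

Step 2
Reactants: 4 (11-bromoundecyl)benzene; 5 (S)-2-methyloxirane
Product: 7 (2S)-14-phenyltetradecan-2-ol, via (11-phenylundecyl)magnesium bromide 6 (not isolated)
Conditions: Mg, THF, 40 °C; then CuI (10 mol%), 5, THF, −30 → 0 °C; then H2O
Reagents that add atoms: none
Why: The Grignard reagent should open the epoxide at its unsubstituted carbon under CuI catalysis (cuprate-type SN2 opening), so the (S) centre of 5 is carried unchanged into the carbinol that later becomes C7.

Step 3
Reactants: 7 (2S)-14-phenyltetradecan-2-ol; 8 bromoacetic acid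
Product: 9 2-{[(2S)-14-phenyltetradecan-2-yl]oxy}acetic acid
Conditions: NaH (3 equiv), THF, 0 °C → reflux; then aq. HCl
Reagents that add atoms: none
Why: Williamson ether synthesis in which the sodium alkoxide displaces bromide from sodium bromoacetate, the C–O bond at the stereocentre not being involved.

Step 4
Reactants: 9 2-{[(2S)-14-phenyltetradecan-2-yl]oxy}acetic acid; 10 (4R)-4-benzyl-1,3-oxazolidin-2-one
Product: 12 (4R)-4-benzyl-3-(2-{[(2S)-14-phenyltetradecan-2-yl]oxy}acetyl)-1,3-oxazolidin-2-one, via mixed pivalic anhydride 11 (not isolated)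
Conditions: PivCl, Et3N, THF, −20 °C; then 10, LiCl, rt
Reagents that add atoms: none
Why: Mixed-anhydride N-acylation in which the oxazolidinone, activated by LiCl/Et3N, should attack the less hindered glycolyl carbonyl of 11.

Step 5
Reactants: 12 (4R)-4-benzyl-3-(2-{[(2S)-14-phenyltetradecan-2-yl]oxy}acetyl)-1,3-oxazolidin-2-one; 13 tert-butyl bromoacetate
Product: 15 tert-butyl (3S)-4-[(4R)-4-benzyl-2-oxo-1,3-oxazolidin-3-yl]-4-oxo-3-{[(2S)-14-phenyltetradecan-2-yl]oxy}butanoate, via sodium Z-enolate 14 (not isolated)
Conditions: NaN(SiMe3)2 (1.1 equiv), THF, −78 °C; then 13 (3 equiv), −78 → −45 °C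
Reagents that add atoms: none
Why: Evans alkylation of a glycolate imide, in which the chelated Z sodium enolate 14 is shielded on one face by the benzyl group of the (R) auxiliary, so the reactive α-bromo ester should enter from the other face and set the future C5 as (S).

Step 6
Reactants: 15 tert-butyl (3S)-4-[(4R)-4-benzyl-2-oxo-1,3-oxazolidin-3-yl]-4-oxo-3-{[(2S)-14-phenyltetradecan-2-yl]oxy}butanoate
Product: 16 tert-butyl (3S)-4-(ethylsulfanyl)-4-oxo-3-{[(2S)-14-phenyltetradecan-2-yl]oxy}butanoate
Conditions: EtSH, n-BuLi, THF, 0 °C; then H2O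
Reagents that add atoms: ethanethiol (as LiSEt), CCS
Why: Thiolate transacylation, in which the weakly basic lithium ethanethiolate should attack the exocyclic imide carbonyl selectively and leave the tert-butyl ester and the α-stereocentre untouched.

Step 7
Reactants: 16 tert-butyl (3S)-4-(ethylsulfanyl)-4-oxo-3-{[(2S)-14-phenyltetradecan-2-yl]oxy}butanoate
Product: 17 tert-butyl (3S)-4-oxo-3-{[(2S)-14-phenyltetradecan-2-yl]oxy}pentanoate
Conditions: Me2CuLi (from MeLi and CuI), Et2O, −78 → −40 °C; then aq. NH4Cl
Reagents that add atoms: lithium dimethylcuprate Me2CuLi, [Li+].C[Cu-]C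
Why: Acyl substitution of a thioester by a lithium dialkylcuprate should stop at the methyl ketone at low temperature and spare the tert-butyl ester.

Step 8
Reactants: 17 tert-butyl (3S)-4-oxo-3-{[(2S)-14-phenyltetradecan-2-yl]oxy}pentanoate
Product: 21 tert-butyl 2-[(2S,5S)-3,5-dimethyl-5-(12-phenyldodecyl)-2,5-dihydrofuran-2-yl]acetate, via lithium alkoxide adduct 18 (not isolated), via diazoalkene 19 (not isolated), via alkylidene carbene 20 (not isolated)
Conditions: TMSCHN2, n-BuLi, THF, −78 °C; then 17, −78 °C → rt; then H2O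
Reagents that add atoms: trimethylsilyldiazomethane (as its lithium salt), C[Si](C)(C)C=[N+]=[N-]
Why: Lithiated trimethylsilyldiazomethane adds to the C1 ketone, the adduct 18 loses lithium trimethylsilanolate in a Peterson-type elimination to give the diazoalkene 19, and loss of N2 gives the singlet alkylidene carbene 20, whose carbene carbon (C8, delivered by the reagent) inserts into the C7–H bond in a concerted three-centre transition state. The closest known reaction type is the alkylidene carbene 1,5 C–H insertion of α-alkoxy ketones to 2,5-dihydrofurans, with the carbene generated as in the Seyferth–Gilbert/Colvin homologation. Ring B closes by 1,5 C–H insertion through a five-membered array that runs over O6 (C8–C1–C5–O6–C7), not by a polar or radical cyclisation. C7 is controlled by the (S) carbinol centre of the ether, because the insertion replaces H by C8 with retention of configuration, and C5 is not touched. The step needs the 1,5 insertion to outrun the 1,2-methyl shift to an alkyne, attack of the alkoxide of 18 on the ester, and enolisation at C5. The substrate secures this because the C7–H bond is the only 1,5 C–H bond, is tertiary and is activated by the lone pair of O6, while the bulky tert-butyl ester and the low temperature of the addition should hold back the side reactions.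

Step 9
Reactants: 21 tert-butyl 2-[(2S,5S)-3,5-dimethyl-5-(12-phenyldodecyl)-2,5-dihydrofuran-2-yl]acetate
Product: 22 plakortone L [(1S,5S,7S)-1,7-dimethyl-7-(12-phenyldodecyl)-2,6-dioxabicyclo[3.3.0]octan-3-one]
Conditions: Co(salen) complex C36H52CoN2O2 [N,N′-bis(3,5-di-tert-butylsalicylidene)-1,2-cyclohexanediaminocobalt, divalent cobalt] (5 mol%), N-fluoro-2,4,6-trimethylpyridinium tetrafluoroborate, (Me2SiH)2O, PhCF3, rt
Reagents that add atoms: none
Why: Metal-hydride hydrogen atom transfer from a cobalt hydride to C8 should give the tertiary C1 radical (Markovnikov), which after oxidation at cobalt is captured by the ester carbonyl oxygen with loss of the tert-butyl group as 2-methylpropene (radical–polar crossover hydroacyloxylation of an alkenyl ester), and because a five-membered lactone can only be fused cis to ring B the C1–O2 bond forms on the face of the C5 side chain and sets C1 as (S).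

Compound list
1 | 11-bromoundec-1-ene | C=CCCCCCCCCCBr | starting material
2 | iodobenzene | Ic1ccccc1 | starting material
3 | B-(11-bromoundecyl)-9-borabicyclo[3.3.1]nonane | BrCCCCCCCCCCCB1C2CCCC1CCC2 | intermediate (not isolated)
4 | (11-bromoundecyl)benzene | BrCCCCCCCCCCCc1ccccc1 | intermediate
5 | (S)-2-methyloxirane | C[C@H]1CO1 | starting material
6 | (11-phenylundecyl)magnesium bromide | Br[Mg]CCCCCCCCCCCc1ccccc1 | intermediate (not isolated)
7 | (2S)-14-phenyltetradecan-2-ol | C[C@H](O)CCCCCCCCCCCCc1ccccc1 | intermediate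
8 | bromoacetic acid | OC(=O)CBr | starting material
9 | 2-{[(2S)-14-phenyltetradecan-2-yl]oxy}acetic acid | OC(=O)CO[C@@H](C)CCCCCCCCCCCCc1ccccc1 | intermediate
10 | (4R)-4-benzyl-1,3-oxazolidin-2-one | O=C1OC[C@@H](Cc2ccccc2)N1 | starting material
11 | mixed anhydride of 9 and pivalic acid | CC(C)(C)C(=O)OC(=O)CO[C@@H](C)CCCCCCCCCCCCc1ccccc1 | intermediate (not isolated)
12 | (4R)-4-benzyl-3-(2-{[(2S)-14-phenyltetradecan-2-yl]oxy}acetyl)-1,3-oxazolidin-2-one | O=C1OC[C@@H](Cc2ccccc2)N1C(=O)CO[C@@H](C)CCCCCCCCCCCCc1ccccc1 | intermediate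
13 | tert-butyl bromoacetate | CC(C)(C)OC(=O)CBr | starting material
14 | sodium (Z)-enolate of 12 | [Na+].O=C1OC[C@@H](Cc2ccccc2)N1/C([O-])=C/O[C@@H](C)CCCCCCCCCCCCc1ccccc1 | intermediate (not isolated)
15 | tert-butyl (3S)-4-[(4R)-4-benzyl-2-oxo-1,3-oxazolidin-3-yl]-4-oxo-3-{[(2S)-14-phenyltetradecan-2-yl]oxy}butanoate | O=C1OC[C@@H](Cc2ccccc2)N1C(=O)[C@H](CC(=O)OC(C)(C)C)O[C@@H](C)CCCCCCCCCCCCc1ccccc1 | intermediate
16 | tert-butyl (3S)-4-(ethylsulfanyl)-4-oxo-3-{[(2S)-14-phenyltetradecan-2-yl]oxy}butanoate | CCSC(=O)[C@H](CC(=O)OC(C)(C)C)O[C@@H](C)CCCCCCCCCCCCc1ccccc1 | intermediate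
17 | tert-butyl (3S)-4-oxo-3-{[(2S)-14-phenyltetradecan-2-yl]oxy}pentanoate | CC(=O)[C@H](CC(=O)OC(C)(C)C)O[C@@H](C)CCCCCCCCCCCCc1ccccc1 | intermediate
18 | lithium alkoxide from addition of lithiated trimethylsilyldiazomethane to the ketone of 17 (carbinol centre undefined) | [Li+].[O-]C(C)(C(=[N+]=[N-])[Si](C)(C)C)[C@H](CC(=O)OC(C)(C)C)O[C@@H](C)CCCCCCCCCCCCc1ccccc1 | intermediate (not isolated)
19 | diazoalkene, tert-butyl (3S)-5-diazo-4-methyl-3-{[(2S)-14-phenyltetradecan-2-yl]oxy}pent-4-enoate | [N-]=[N+]=C=C(C)[C@H](CC(=O)OC(C)(C)C)O[C@@H](C)CCCCCCCCCCCCc1ccccc1 | intermediate (not isolated)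
20 | alkylidene carbene from 19 by loss of N2 | [C]=C(C)[C@H](CC(=O)OC(C)(C)C)O[C@@H](C)CCCCCCCCCCCCc1ccccc1 | intermediate (not isolated)
21 | tert-butyl 2-[(2S,5S)-3,5-dimethyl-5-(12-phenyldodecyl)-2,5-dihydrofuran-2-yl]acetate | C[C@]1(CCCCCCCCCCCCc2ccccc2)C=C(C)[C@H](CC(=O)OC(C)(C)C)O1 | intermediate
22 | plakortone L, (1S,5S,7S)-1,7-dimethyl-7-(12-phenyldodecyl)-2,6-dioxabicyclo[3.3.0]octan-3-one | C[C@]1(CCCCCCCCCCCCc2ccccc2)C[C@]2(C)OC(=O)C[C@@H]2O1 | target

Total step count: 9
Longest linear sequence: 9 steps (1 to 22)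

Steps most likely to fail

1. Step 8 (key step). The tertiary lithium alkoxide of 18 may close onto the tert-butyl ester before the silanolate is lost. The basic reagent may also enolise the ketone and erode the configuration at C5, and the carbene may be intercepted by the ester carbonyl oxygen. Fallback: setting out from 17, a base-free Ramirez dibromo-olefination (CBr4, PPh3, toluene, 80 °C) should give the 1,1-dibromoalkene F1. Bromine–lithium exchange (n-BuLi, THF, −100 °C) should then give the lithium carbenoid F2, which on warming loses LiBr and inserts into the same C7–H bond with retention. No alkoxide is formed on this way, and it comes back to the route at 21.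

2. Step 9. Hydrogen atom transfer to the hindered, trisubstituted ring alkene may be slow, and reversible transfer may move the double bond into conjugation with O6 instead of leading to lactonisation. Fallback: setting out from 21, iodolactonisation of the tert-butyl ester (I2, NaHCO3, MeCN, 0 °C) should give the iodolactone F3. Here the ester carbonyl opens the iodonium ion from the face of the C5 side chain and the tert-butyl group is lost. Radical deiodination (Bu3SnH, AIBN, toluene, 80 °C) then comes back to the route at 22.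

3. Step 5. The sodium glycolate enolate 14 is thermally labile and may decompose before the bromoacetate has reacted, and a second alkylation or O-alkylation may compete. Fallback: setting out from 12, the same enolate is alkylated with allyl iodide (NaN(SiMe3)2, THF, −78 → −45 °C), the most reactive class of electrophile for such enolates, to give the allyl imide F4 with the same facial control. Ozonolysis (O3, CH2Cl2, −78 °C; then PPh3) should give the aldehyde F5, and Pinnick oxidation (NaClO2, NaH2PO4, 2-methylbut-2-ene, t-BuOH/H2O) the acid F6. Esterification with tert-butyl 2,2,2-trichloroacetimidate (cat. BF3·OEt2, CH2Cl2/cyclohexane) comes back to the route at 15.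

Further compounds
F1 | step 8 | tert-butyl (3S)-5,5-dibromo-4-methyl-3-{[(2S)-14-phenyltetradecan-2-yl]oxy}pent-4-enoate | BrC(Br)=C(C)[C@H](CC(=O)OC(C)(C)C)O[C@@H](C)CCCCCCCCCCCCc1ccccc1
F2 | step 8 | tert-butyl (3S)-5-bromo-5-lithio-4-methyl-3-{[(2S)-14-phenyltetradecan-2-yl]oxy}pent-4-enoate (lithium carbenoid) | [Li]C(Br)=C(C)[C@H](CC(=O)OC(C)(C)C)O[C@@H](C)CCCCCCCCCCCCc1ccccc1
F3 | step 9 | 8-iodo-1,7-dimethyl-7-(12-phenyldodecyl)-2,6-dioxabicyclo[3.3.0]octan-3-one (ring stereocentres as in 22; iodine trans to O2) | C[C@]1(CCCCCCCCCCCCc2ccccc2)[C@@H](I)[C@]2(C)OC(=O)C[C@@H]2O1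
F4 | step 5 | (4R)-4-benzyl-3-[(2S)-2-{[(2S)-14-phenyltetradecan-2-yl]oxy}pent-4-enoyl]-1,3-oxazolidin-2-one | O=C1OC[C@@H](Cc2ccccc2)N1C(=O)[C@H](CC=C)O[C@@H](C)CCCCCCCCCCCCc1ccccc1
F5 | step 5 | (3S)-4-[(4R)-4-benzyl-2-oxo-1,3-oxazolidin-3-yl]-4-oxo-3-{[(2S)-14-phenyltetradecan-2-yl]oxy}butanal | O=C1OC[C@@H](Cc2ccccc2)N1C(=O)[C@H](CC=O)O[C@@H](C)CCCCCCCCCCCCc1ccccc1
F6 | step 5 | (3S)-4-[(4R)-4-benzyl-2-oxo-1,3-oxazolidin-3-yl]-4-oxo-3-{[(2S)-14-phenyltetradecan-2-yl]oxy}butanoic acid | O=C1OC[C@@H](Cc2ccccc2)N1C(=O)[C@H](CC(=O)O)O[C@@H](C)CCCCCCCCCCCCc1ccccc1
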